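If you repeat these runs, watch second substrate and reagent together, as a pair of concentrations.

    starting material + reagent → target (k1 = 1.18 M⁻¹ s⁻¹)
    second substrate + reagent → second product (k2 = 0.0274 M⁻¹ s⁻¹)
    starting material + second substrate → cross product (k3 = 3.71 M⁻¹ s⁻¹)
    starting material + protic impurity → quenched substrate (k4 = 0.0961 M⁻¹ s⁻¹)
    starting material ⇌ dormant form (K5 = 0.555, k5 = 0.0118 s⁻¹)

all flasks: starting material 0.10 M; protic impurity 0.0500 M

|  | reagent | second substrate | remark | time |
|---|---|---|---|---|
| noon | 1.10 equiv | 1.00 equiv | a single well-mixed tank run continuously and read at steady state, 80 s in it on average |  |
| midnight | 1.10 equiv (fed, over 40.0 s) | 1.00 equiv | all but reagent at the start; reagent goes in evenly over 40.0 s, the run ends at 80 s | 80 s |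
| autumn | 1.10 equiv | 1.00 equiv | everything together in a closed stirred flask, run for 80 s | 80 s |
| dusk | 1.10 equiv | 1.00 equiv (fed, over 40.0 s) | a stirred flask in which second substrate is dosed at a steady rate over 40.0 s without added volume, worked up at 80 s | 80 s |

- the stated concentrations are those of everything mixed, before any reaction; amounts are the same in each set-up
- the feed brings no volume worth counting
- run time (midnight): 80 s

* the set-up with the highest amount of target at the outlet or at the end, in percent of the starting material put in ("none" if the first two lie within 2 percentage points) (noon / midnight / autumn / dusk / none)
* amount of target at the outlet or at the end, in percent of the starting material put in, noon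
* amount of target at the outlet or at the end, in percent of the starting material put in, midnight
* amount of target at the outlet or at the end, in percent of the starting material put in, autumn
* amount of target at the outlet or at the end, in percent of the starting material put in, dusk

As charged, starting material leaves fastest by the cross step, with a half-life of 1.9 s against 5.3 s by the target step. Both steps are first order in starting material, so my reckoning compares only what multiplies it. With reagent at 0.110 M, the two steps take starting material equally fast when second substrate stands at 1.18 M⁻¹ s⁻¹ times reagent over 3.71 M⁻¹ s⁻¹, which is 0.0350 M: the break-even level.

Autumn opens with second substrate at 0.100 M, which is 2.86 times break-even, so the target's opening share is 25.9%. In dusk, if the cross step eats the feed of 0.002500 M s⁻¹ as it arrives, second substrate holds near 0.006739 M, well under break-even. The opening share is then 83.9%. These are opening shares, not yields, but I put dusk above autumn.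

The forecast names dusk as best, with 36% for noon, 23% for midnight, 33.5% for autumn and 63% for dusk, on the ground of “keeping second substrate scarce while reagent is plentiful”.

The simulation gives 34.1% for noon, 11.2% for midnight, 32.0% for autumn and 64.5% for dusk, so dusk is best. The forecast parts from it at midnight, standing 12 percentage points above.

In dusk, starting material stood at its highest, 0.100 M, and the run ended with cross product at 30.0% beside the target; counting the reagent taken up by that target, break-even had sunk from 0.0350 M to 0.0145 M. In noon, the tank read reagent at 0.0701 M, which puts break-even at 0.0223 M, and its outlet ratio of target to cross product, 0.599, puts second substrate there at 0.0373 M.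

The numbers were drawn at random within sensible limits; the run is a simulation.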